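## Retrosynthetic overview

1. Last bond: C6 of ring A to the bridging CH2, made with reversed polarity. Ring A enters as its phenyliodonium ylide (an enolonium equivalent) and the rest of the molecule as a benzylic boronate (a homoenolate-type carbon nucleophile), joined by Pd(OAc)2 catalysis.
2. The benzylic boronate comes from the pentamer (rings B–F) by aminomethylation of its single free ring CH and conjugate borylation of the derived ortho-quinone methide.
3. The pentamer comes from the Mannich base of the ring F ketone and the symmetric tetramer (rings B–E). The tetramer comes from butyrylphloroglucinol by two formaldehyde doublings (monomer, dimer, tetramer).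
4. Ring A comes from butyrylphloroglucinol by gem-dimethylation (dearomatisation), then PhI(OAc)2.
5. No ring is built: all six carbocycles are bought as phloroglucinol or 2-methylphloroglucinol. Order of elaboration: rings B–E, then ring F, then ring A last.

Assumption: the target has no stereocentre and no configurationally defined double bond (C4 of ring A carries two identical methyl groups), so the "single enantiomer" is the achiral compound itself, drawn as the given tautomer.

## Route

Step 1
Reactants: 1 phloroglucinol; 2 butanoyl chloride
Product: 3 1-(2,4,6-trihydroxyphenyl)butan-1-one (butyrylphloroglucinol)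
Conditions: AlCl3 (3.5 equiv), PhNO2, 60 °C, 3 h; ice/2 M HCl
Reagents that add atoms: none
Why: Friedel–Crafts acylation of the electron-rich triol stops at the mono-ketone because the first acyl group deactivates the ring as a hydrogen-bonded vinylogous acid; no stereocentre is formed.

Step 2
Reactants: 3 1-(2,4,6-trihydroxyphenyl)butan-1-one (4 equiv; two molecules react)
Product: 4 bis(3-butanoyl-2,4,6-trihydroxyphenyl)methane
Conditions: 37% aq. HCHO (1 equiv per 4 equiv of 3), NaOH (0.2 equiv), H2O/EtOH, 0 °C to rt, 30 min; 1 M HCl; excess 3 recovered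
Reagents that add atoms: formaldehyde, C=O
Why: Base-catalysed phenol–formaldehyde condensation (hydroxymethylation, loss of water to the ortho-quinone methide, Michael addition of a second phenolate); the excess of 3 holds the reaction at the dimer and no stereocentre is formed.

Step 3
Reactants: 4 bis(3-butanoyl-2,4,6-trihydroxyphenyl)methane (4 equiv; two molecules react)
Product: 5 linear tetramer of rings B–E (four 5-butanoyl-2,4,6-trihydroxyphenyl rings joined through three CH2 bridges; each end ring keeps one free ring CH)
Conditions: 37% aq. HCHO (1 equiv per 4 equiv of 4), NaOH (0.2 equiv), H2O/EtOH, 0 °C to rt, 30 min; 1 M HCl; excess 4 recovered (Sephadex LH-20)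
Reagents that add atoms: formaldehyde, C=O
Why: The same phenol–formaldehyde condensation; each ring of 4 has only one free CH, so only the linear tetramer can form, and the excess of 4 suppresses the octamer.

Step 4
Reactants: 6 2-methylbenzene-1,3,5-triol (2-methylphloroglucinol); 2 butanoyl chloride
Product: 7 1-(2,4,6-trihydroxy-3-methylphenyl)butan-1-one (ring F ketone)
Conditions: AlCl3 (3.5 equiv), PhNO2, 60 °C, 3 h; ice/2 M HCl
Reagents that add atoms: none
Why: Friedel–Crafts acylation at one of the two equivalent free positions of 6 gives a single regioisomer and stops at the mono-ketone; no stereocentre is formed.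

Step 5
Reactants: 7 1-(2,4,6-trihydroxy-3-methylphenyl)butan-1-one; 5 linear tetramer of rings B–E (3 equiv)
Product: 9 pentamer of rings B–F (tetramer 5 carrying on one end ring a (3-butanoyl-2,4,6-trihydroxy-5-methylphenyl)methyl group; ring B keeps its free ring CH), via dimethylaminomethyl ketone 8 (not isolated)
Conditions: 37% aq. HCHO (1.0 equiv), 40% aq. Me2NH (1.1 equiv), EtOH, rt, 2 h; evaporate; then 5 (3 equiv), 1,4-dioxane, 90 °C, 3 h; excess 5 recovered
Reagents that add atoms: formaldehyde, C=O; dimethylamine, CNC (held in 8 only)
Why: Phenolic Mannich reaction at the only free ring CH of 7, then thermal loss of Me2NH gives the ortho-quinone methide, which a terminal ring CH of the excess tetramer 5 captures by Michael addition; because the methylene carbon is fixed on ring F before 5 is added, 5 cannot couple with itself.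

Step 6
Reactants: 9 pentamer of rings B–F
Product: 11 pentamer benzylic boronate (9 carrying a (4,4,5,5-tetramethyl-1,3,2-dioxaborolan-2-yl)methyl group at the free position of ring B), via aminomethylated pentamer 10 (not isolated)
Conditions: 37% aq. HCHO (1.0 equiv), 40% aq. Me2NH (1.1 equiv), MeOH, rt, 2 h; evaporate; then B2pin2 (3 equiv), CuCl (10 mol%), Xantphos (10 mol%), NaOMe (20 mol%), THF/MeOH 4:1, 40 °C, Ar; used crude
Reagents that add atoms: formaldehyde, C=O; bis(pinacolato)diboron, CC1(C)OB(OC1(C)C)B1OC(C)(C)C(C)(C)O1; dimethylamine, CNC (held in 10 only)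
Why: Proposed new method: the Mannich base 10 loses Me2NH on warming to give the terminal ortho-quinone methide, and the copper boryl species formed from CuCl, methoxide and B2pin2 adds its boryl group to the exocyclic carbon (1,4-addition, then protonation by MeOH), so the normally electrophilic benzylic carbon becomes a nucleophilic C–B carbon that is β to the carbonyls of the keto form of ring B (a homoenolate-type reagent); the closest known reaction type is the CuCl/alkoxide-catalysed conjugate borylation of enones and para-quinone methides with B2pin2, and no stereocentre is formed.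

Step 7
Reactants: 3 1-(2,4,6-trihydroxyphenyl)butan-1-one
Product: 12 2-butanoyl-3,5-dihydroxy-4,4-dimethylcyclohexa-2,5-dien-1-one (butyrylfilicinic acid, ring A)
Conditions: NaOMe (3.2 equiv), MeI (2.4 equiv), MeOH, 0 °C to rt, 16 h; 1 M HCl; chromatography removes the mono- and trimethyl congeners
Reagents that add atoms: iodomethane, CI
Why: C-alkylation of the ambident phloroglucinolate with MeI, the second methyl entering at the already methylated and most electron-rich carbon so that the ring is dearomatised to the β,β'-triketone (gem-dimethylation, typically about 40%); the new quaternary carbon carries two identical methyl groups and is not a stereocentre.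

Step 8
Reactants: 12 butyrylfilicinic acid
Product: 13 phenyliodonium ylide of 12 at C6 (phenyliodonium 3-butanoyl-4-hydroxy-5,5-dimethyl-2,6-dioxocyclohex-3-en-1-ide)
Conditions: PhI(OAc)2 (1.05 equiv), KOH (2.0 equiv), MeOH, 0 °C, 1 h; ice-water, pH 5–6, filter; store cold and dark
Reagents that add atoms: (diacetoxyiodo)benzene, CC(=O)OI(OC(C)=O)c1ccccc1
Why: Standard preparation of a β-dicarbonyl phenyliodonium ylide: the enolate carbon C6 (C2 is blocked by the butanoyl group) displaces acetate from trivalent iodine and the second acetate leaves on deprotonation, which turns the nucleophilic enol carbon into an enolonium equivalent.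

Step 9
Reactants: 11 pentamer benzylic boronate; 13 phenyliodonium ylide of butyrylfilicinic acid (1.5 equiv)
Product: 14 target CNP0309827.0 (rings A–F joined by five CH2 bridges)
Conditions: Pd(OAc)2 (5 mol%), P(t-Bu)3·HBF4 (10 mol%), LiOH (20 equiv), degassed DME/H2O 3:1, 0 °C to rt, 4 h, dark; 1 M HCl to pH 2; Sephadex LH-20
Reagents that add atoms: none
Why: Proposed new method: zerovalent palladium inserts into the C6–I bond of the ylide 13 with loss of PhI, the benzyl group of 11 passes from the boronate (activated internally by the ortho-phenoxide) to divalent palladium, and reductive elimination forms the C6–CH2 bond between two carbons that are both natural nucleophiles; the closest known reaction type is the Suzuki-type coupling of phenyliodonium zwitterions of 4-hydroxycoumarin and 2-hydroxy-1,4-naphthoquinone with boronic acids (Pd, LiOH, DME/H2O, rt), combined with the Suzuki–Miyaura coupling of benzylboronates, and no stereocentre is formed.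

## Compound list

1 | phloroglucinol (benzene-1,3,5-triol) | Oc1cc(O)cc(O)c1 | starting material
2 | butanoyl chloride | CCCC(=O)Cl | starting material
3 | 1-(2,4,6-trihydroxyphenyl)butan-1-one (butyrylphloroglucinol) | CCCC(=O)c1c(O)cc(O)cc1O | intermediate
4 | bis(3-butanoyl-2,4,6-trihydroxyphenyl)methane | CCCC(=O)c1c(O)cc(O)c(Cc2c(O)cc(O)c(C(=O)CCC)c2O)c1O | intermediate
5 | linear tetramer of rings B–E, free ring CH on both end rings | CCCC(=O)c1c(O)cc(O)c(Cc2c(O)c(Cc3c(O)c(Cc4c(O)cc(O)c(C(=O)CCC)c4O)c(O)c(C(=O)CCC)c3O)c(O)c(C(=O)CCC)c2O)c1O | intermediate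
6 | 2-methylbenzene-1,3,5-triol (2-methylphloroglucinol) | Cc1c(O)cc(O)cc1O | starting material
7 | 1-(2,4,6-trihydroxy-3-methylphenyl)butan-1-one (ring F ketone) | CCCC(=O)c1c(O)cc(O)c(C)c1O | intermediate
8 | 1-[3-(dimethylaminomethyl)-2,4,6-trihydroxy-5-methylphenyl]butan-1-one (Mannich base of 7, not isolated) | CCCC(=O)c1c(O)c(CN(C)C)c(O)c(C)c1O | intermediate
9 | pentamer of rings B–F, free ring CH on ring B | CCCC(=O)c1c(O)cc(O)c(Cc2c(O)c(Cc3c(O)c(Cc4c(O)c(Cc5c(O)c(C)c(O)c(C(=O)CCC)c5O)c(O)c(C(=O)CCC)c4O)c(O)c(C(=O)CCC)c3O)c(O)c(C(=O)CCC)c2O)c1O | intermediate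
10 | pentamer with CH2NMe2 at the free position of ring B (Mannich base of 9, not isolated) | CCCC(=O)c1c(O)c(CN(C)C)c(O)c(Cc2c(O)c(Cc3c(O)c(Cc4c(O)c(Cc5c(O)c(C)c(O)c(C(=O)CCC)c5O)c(O)c(C(=O)CCC)c4O)c(O)c(C(=O)CCC)c3O)c(O)c(C(=O)CCC)c2O)c1O | intermediate
11 | pentamer with CH2–B(pinacolato) at the free position of ring B (benzylic boronate) | CCCC(=O)c1c(O)c(CB6OC(C)(C)C(C)(C)O6)c(O)c(Cc2c(O)c(Cc3c(O)c(Cc4c(O)c(Cc5c(O)c(C)c(O)c(C(=O)CCC)c5O)c(O)c(C(=O)CCC)c4O)c(O)c(C(=O)CCC)c3O)c(O)c(C(=O)CCC)c2O)c1O | intermediate
12 | 2-butanoyl-3,5-dihydroxy-4,4-dimethylcyclohexa-2,5-dien-1-one (butyrylfilicinic acid) | CCCC(=O)C1=C(O)C(C)(C)C(O)=CC1=O | intermediate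
13 | phenyliodonium ylide of 12 at C6 | CCCC(=O)C1=C(O)C(C)(C)C(=O)[C-]([I+]c2ccccc2)C1=O | intermediate
14 | CNP0309827.0, hexamer of rings A–F | CCCC(=O)C1=C(O)C(C)(C)C(O)=C(Cc2c(O)c(Cc3c(O)c(Cc4c(O)c(Cc5c(O)c(Cc6c(O)c(C)c(O)c(C(=O)CCC)c6O)c(O)c(C(=O)CCC)c5O)c(O)c(C(=O)CCC)c4O)c(O)c(C(=O)CCC)c3O)c(O)c(C(=O)CCC)c2O)C1=O | target

## Step count and risk

Total step count: 9 steps (two of them, steps 5 and 6, run as two-stage one-pot operations).

Longest linear sequence: 6 steps (1 → 3 → 4 → 5 → 9 → 11 → 14, that is steps 1, 2, 3, 5, 6 and 9).

Three steps most likely to fail: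

First, step 9. The Pd(OAc)2-catalysed coupling is unprecedented on a polyphenolate of this size. The likely failures are protodeboronation of 11, reduction of 13 back to 12, and base-induced scrambling of the methylene bridges. The fallback sets out from 9 and 12 and comes back at 14. It makes the same bond with normal polarity: 9 is aminomethylated exactly as in the first stage of step 6, but the aminomethylated pentamer 10 is now filtered off as its zwitterion. Heating 10 with 12 (1.5 equiv) in 1,4-dioxane at 90 °C releases Me2NH, and C6 of 12 adds to the ortho-quinone methide to give 14. This fallback makes no new compound F0.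

Second, step 6. CuCl may be sequestered by the polyphenolate, the zwitterionic Mannich base may be insoluble, and the phenolic benzylboronate may not survive. The fallback sets out from 9 and comes back at 11. 9 is condensed with 37% aq. HCHO and p-toluenesulfinic acid (MeOH/H2O, 40 °C) to give the neutral, chromatographable pentamer benzylic p-tolyl sulfone F1. NaOMe in THF/MeOH at rt then expels sulfinate. The ortho-quinone methide is trapped without any copper by the methoxide adduct of B2pin2 (Lewis-base-activated diboron), giving 11.

Third, step 3. The doubling is statistical and can drift to octamers or scramble bridges. The fallback sets out from 4 and comes back at 5. 4 is aminomethylated on both end rings (37% aq. HCHO 2.2 equiv, 40% aq. Me2NH 2.4 equiv, EtOH, rt) to the bis(dimethylaminomethyl) dimer F2, isolated as its zwitterion. Heating F2 with a large excess of monomer 3 (10 equiv, 1,4-dioxane, 90 °C) caps each released ortho-quinone methide with one molecule of 3. The tetramer length is then fixed by construction instead of by stoichiometry.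

## Further compounds

F0 | step 9 | none | none
F1 | step 6 | pentamer of rings B–F with CH2–SO2(4-methylphenyl) at the free position of ring B (benzylic p-tolyl sulfone) | CCCC(=O)c1c(O)c(CS(=O)(=O)c6ccc(C)cc6)c(O)c(Cc2c(O)c(Cc3c(O)c(Cc4c(O)c(Cc5c(O)c(C)c(O)c(C(=O)CCC)c5O)c(O)c(C(=O)CCC)c4O)c(O)c(C(=O)CCC)c3O)c(O)c(C(=O)CCC)c2O)c1O
F2 | step 3 | bis[3-butanoyl-5-(dimethylaminomethyl)-2,4,6-trihydroxyphenyl]methane (bis-Mannich base of 4) | CCCC(=O)c1c(O)c(CN(C)C)c(O)c(Cc2c(O)c(CN(C)C)c(O)c(C(=O)CCC)c2O)c1O
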